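## Retrosynthetic overview

1. Target 19 ⇐ Negishi acylation of the acid chloride of lactone acid 14 with 2-(furan-3-yl)ethylzinc iodide; the furan enters last.
2. 14 ⇐ desymmetrising γ-lactonisation of a C2-symmetric diacid: the ring carbon carrying the side chain is not a stereocentre until cis ring closure creates it and tells the two identical carboxyls apart.
3. Both carbinol centres ⇐ L-proline anti-aldol of hydroxyacetone with the C2-symmetric aldehyde 9 (catalyst control).
4. 9 ⇐ one-carbon homologation of C2-symmetric keto diester 5 ⇐ twofold asymmetric methylation of 2-oxo-1,3-diester 3.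
5. Ring order: the cyclohexane is bought (in 1), the γ-lactone is closed in step 8, the furan is bought and attached in step 10.

Assumption: the sense of induction of the phase-transfer catalyst in step 2 is fixed in a pilot run and the antipode that gives (1S,3S)-5 is used.

## Route

Step 1
Reactants: 1 tert-butyl 2-oxocyclohexane-1-carboxylate
Product: 3 di-tert-butyl 2-oxocyclohexane-1,3-dicarboxylate, via dilithium dianion 2 (not isolated)
Conditions: LDA (3.1 equiv), THF, −78 → 0 °C; Boc2O (1.1 equiv), −78 °C → rt; 1 M HCl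
Reagents that add atoms: di-tert-butyl dicarbonate CC(C)(C)OC(=O)OC(=O)OC(C)(C)C
Why: Huckin–Weiler β-keto ester dianion chemistry puts the new ester on the α'-carbon by Claisen-type C-acylation, the extra equivalent of base absorbs the more acidic product, and no stereocentre is fixed (3 is a keto/enol mixture).

Step 2
Reactants: 3 di-tert-butyl 2-oxocyclohexane-1,3-dicarboxylate
Product: 5 di-tert-butyl (1S,3S)-1,3-dimethyl-2-oxocyclohexane-1,3-dicarboxylate, via monomethyl keto diester 4 (not isolated)
Conditions: MeI (5 equiv), Cs2CO3 (3 equiv), 3,4,5-trifluorophenyl-NAS bromide (3 mol%, enantiomer giving the 1S,3S diester), toluene, −20 °C; silica gel removes the meso isomer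
Reagents that add atoms: iodomethane CI
Why: Proposed new method: twofold catalyst-controlled phase-transfer C-methylation of a cyclic bis(β-keto ester), in which each enolate is ion-paired with the chiral N-spiro ammonium cation so that both quaternary centres are set with the same sense and the meso by-product carries off most of the minor-sense material; the closest known reaction type is the Maruoka asymmetric phase-transfer alkylation of tert-butyl 2-oxocycloalkanecarboxylates to α-quaternary β-keto esters.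

Step 3
Reactants: 5 di-tert-butyl (1S,3S)-1,3-dimethyl-2-oxocyclohexane-1,3-dicarboxylate
Product: 6 di-tert-butyl (1S,3S)-1,3-dimethyl-2-methylidenecyclohexane-1,3-dicarboxylate
Conditions: Cp2TiMe2 (2.5 equiv), toluene, 70 °C, dark
Reagents that add atoms: dimethyltitanocene C[Ti](C)(C1C=CC=C1)C1C=CC=C1
Why: Petasis methylenation (Cp2Ti=CH2, [2+2], cycloreversion) is non-basic, so the non-enolisable, retro-Claisen-prone keto diester and the hindered tert-butyl esters survive, and no stereocentre changes.

Step 4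
Reactants: 6 di-tert-butyl (1S,3S)-1,3-dimethyl-2-methylidenecyclohexane-1,3-dicarboxylate
Product: 8 di-tert-butyl (1S,3S)-2-(hydroxymethyl)-1,3-dimethylcyclohexane-1,3-dicarboxylate, via alkylborane 7 (not isolated)
Conditions: BH3·THF, THF, 0 °C → rt; then 3 M NaOH, 30% H2O2, 0 °C
Reagents that add atoms: hydrogen peroxide OO
Why: Brown hydroboration–oxidation puts boron on the terminal carbon, and because the C2 axis makes the two alkene faces homotopic the new ring CH is not a stereocentre, so no facial selectivity is needed.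

Step 5
Reactants: 8 di-tert-butyl (1S,3S)-2-(hydroxymethyl)-1,3-dimethylcyclohexane-1,3-dicarboxylate
Product: 9 di-tert-butyl (1S,3S)-2-formyl-1,3-dimethylcyclohexane-1,3-dicarboxylate
Conditions: Dess–Martin periodinane, CH2Cl2, rt
Reagents that add atoms: none
Why: Dess–Martin oxidation of a primary alcohol under neutral conditions, where enolisation of the aldehyde is harmless because its α-carbon is not stereogenic.

Step 6
Reactants: 9 di-tert-butyl (1S,3S)-2-formyl-1,3-dimethylcyclohexane-1,3-dicarboxylate; 10 hydroxyacetone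
Product: 11 di-tert-butyl (1S,3S)-2-[(1S,2S)-1,2-dihydroxy-3-oxobutyl]-1,3-dimethylcyclohexane-1,3-dicarboxylate
Conditions: L-proline (30 mol%), 10 (10 equiv), DMSO, rt, 3–5 d
Reagents that add atoms: none
Why: List-type L-proline enamine aldol, in which the enamine of the hydroxylated carbon attacks the Re face of the aldehyde through the acid-bound chair-like transition state and sets both carbinol centres as the anti-(1S,2S)-diol under catalyst control; the aldehyde is too hindered to self-condense.

Step 7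
Reactants: 11 di-tert-butyl (1S,3S)-2-[(1S,2S)-1,2-dihydroxy-3-oxobutyl]-1,3-dimethylcyclohexane-1,3-dicarboxylate
Product: 12 di-tert-butyl (1S,3S)-2-[(1S,2S)-2-acetoxy-1-hydroxy-3-oxobutyl]-1,3-dimethylcyclohexane-1,3-dicarboxylate
Conditions: Ac2O (1.2 equiv), pyridine, CH2Cl2, 0 °C
Reagents that add atoms: acetic anhydride CC(=O)OC(C)=O
Why: Selective O-acetylation of the accessible hydroxyl next to the ketone, the other hydroxyl being shielded by the ring carbon between two quaternary centres; acetylating first also keeps this oxygen from lactonising in step 8.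

Step 8
Reactants: 12 di-tert-butyl (1S,3S)-2-[(1S,2S)-2-acetoxy-1-hydroxy-3-oxobutyl]-1,3-dimethylcyclohexane-1,3-dicarboxylate
Product: 14 (3S,3aR,4S,7aS)-3-[(1S)-1-acetoxy-2-oxopropyl]-4,7a-dimethyl-1-oxooctahydro-2-benzofuran-4-carboxylic acid, via hydroxy diacid 13 (not isolated)
Conditions: TFA/CH2Cl2 1:3, 0 °C → rt; then toluene, 50 °C
Reagents that add atoms: none
Why: Acidolysis of both tert-butyl esters followed by acid-catalysed γ-lactonisation, which should close onto the cis carboxyl because the cis-fused bicycle forms through a flattened chair whereas the trans-fused lactone needs extra puckering against the 1,3-diaxial methyl/carboxyl pair; this desymmetrising step sets the ring-fusion CH as R and leaves the other carboxyl free.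

Step 9
Reactants: 15 2-(furan-3-yl)ethan-1-ol
Product: 16 3-(2-iodoethyl)furan
Conditions: PPh3, I2, imidazole, CH2Cl2, 0 °C → rt
Reagents that add atoms: iodine II
Why: Appel-type iodination of a primary alcohol by SN2 displacement of the oxyphosphonium, which leaves the furan untouched.

Step 10
Reactants: 14 (3S,3aR,4S,7aS)-3-[(1S)-1-acetoxy-2-oxopropyl]-4,7a-dimethyl-1-oxooctahydro-2-benzofuran-4-carboxylic acid; 16 3-(2-iodoethyl)furan
Product: 19 (1S)-1-[(3S,3aR,4S,7aS)-4-[3-(furan-3-yl)propanoyl]-4,7a-dimethyl-1-oxooctahydro-2-benzofuran-3-yl]-2-oxopropyl acetate, via acid chloride 17 (not isolated), via alkylzinc iodide 18 (not isolated)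
Conditions: 14, (COCl)2, DMF (cat.), CH2Cl2, 0 °C → rt, evaporate; 16, Zn dust, LiCl, THF, 40 °C; combine, Pd(PPh3)4 (5 mol%), THF, 0 °C → rt
Reagents that add atoms: none
Why: Acid chloride formation followed by Negishi acylation, in which the alkylzinc iodide tolerates the methyl ketone, acetate and lactone, the acid chloride has no α-hydrogen (no ketene), and the neutral conditions leave every stereocentre and the base-sensitive β-acyloxy ketone untouched.

## Compound list

1 | tert-butyl 2-oxocyclohexane-1-carboxylate | CC(C)(C)OC(=O)C1CCCCC1=O | starting material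
2 | dilithium α,α'-dianion of 1 (not isolated) | [Li+].[Li+].O=C1[CH-]CCCC1=C([O-])OC(C)(C)C | intermediate
3 | di-tert-butyl 2-oxocyclohexane-1,3-dicarboxylate | CC(C)(C)OC(=O)C1CCCC(C(=O)OC(C)(C)C)C1=O | intermediate
4 | di-tert-butyl (1S)-1-methyl-2-oxocyclohexane-1,3-dicarboxylate (not isolated) | CC(C)(C)OC(=O)C1CCC[C@](C)(C(=O)OC(C)(C)C)C1=O | intermediate
5 | di-tert-butyl (1S,3S)-1,3-dimethyl-2-oxocyclohexane-1,3-dicarboxylate | CC(C)(C)OC(=O)[C@@]1(C)CCC[C@](C)(C(=O)OC(C)(C)C)C1=O | intermediate
6 | di-tert-butyl (1S,3S)-1,3-dimethyl-2-methylidenecyclohexane-1,3-dicarboxylate | CC(C)(C)OC(=O)[C@@]1(C)CCC[C@](C)(C(=O)OC(C)(C)C)C1=C | intermediate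
7 | di-tert-butyl (1S,3S)-2-(boranylmethyl)-1,3-dimethylcyclohexane-1,3-dicarboxylate (not isolated) | CC(C)(C)OC(=O)[C@@]1(C)CCC[C@](C)(C(=O)OC(C)(C)C)C1CB | intermediate
8 | di-tert-butyl (1S,3S)-2-(hydroxymethyl)-1,3-dimethylcyclohexane-1,3-dicarboxylate | CC(C)(C)OC(=O)[C@@]1(C)CCC[C@](C)(C(=O)OC(C)(C)C)C1CO | intermediate
9 | di-tert-butyl (1S,3S)-2-formyl-1,3-dimethylcyclohexane-1,3-dicarboxylate | CC(C)(C)OC(=O)[C@@]1(C)CCC[C@](C)(C(=O)OC(C)(C)C)C1C=O | intermediate
10 | hydroxyacetone (1-hydroxypropan-2-one) | CC(=O)CO | starting material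
11 | di-tert-butyl (1S,3S)-2-[(1S,2S)-1,2-dihydroxy-3-oxobutyl]-1,3-dimethylcyclohexane-1,3-dicarboxylate | O[C@H](C(C)=O)[C@@H](O)C1[C@@](C)(C(=O)OC(C)(C)C)CCC[C@]1(C)C(=O)OC(C)(C)C | intermediate
12 | di-tert-butyl (1S,3S)-2-[(1S,2S)-2-acetoxy-1-hydroxy-3-oxobutyl]-1,3-dimethylcyclohexane-1,3-dicarboxylate | CC(=O)O[C@H](C(C)=O)[C@@H](O)C1[C@@](C)(C(=O)OC(C)(C)C)CCC[C@]1(C)C(=O)OC(C)(C)C | intermediate
13 | (1S,3S)-2-[(1S,2S)-2-acetoxy-1-hydroxy-3-oxobutyl]-1,3-dimethylcyclohexane-1,3-dicarboxylic acid (not isolated) | CC(=O)O[C@H](C(C)=O)[C@@H](O)C1[C@@](C)(C(O)=O)CCC[C@]1(C)C(O)=O | intermediate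
14 | (3S,3aR,4S,7aS)-3-[(1S)-1-acetoxy-2-oxopropyl]-4,7a-dimethyl-1-oxooctahydro-2-benzofuran-4-carboxylic acid | CC(=O)O[C@H](C(C)=O)[C@H]1OC(=O)[C@@]2(C)CCC[C@](C)(C(O)=O)[C@@H]12 | intermediate
15 | 2-(furan-3-yl)ethan-1-ol | OCCc1ccoc1 | starting material
16 | 3-(2-iodoethyl)furan | ICCc1ccoc1 | intermediate
17 | (3S,3aS,4S,7aS)-3-[(1S)-1-acetoxy-2-oxopropyl]-4,7a-dimethyl-1-oxooctahydro-2-benzofuran-4-carbonyl chloride (not isolated) | CC(=O)O[C@H](C(C)=O)[C@H]1OC(=O)[C@@]2(C)CCC[C@](C)(C(Cl)=O)[C@@H]12 | intermediate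
18 | [2-(furan-3-yl)ethyl]zinc iodide (not isolated) | I[Zn]CCc1ccoc1 | intermediate
19 | (1S)-1-[(3S,3aR,4S,7aS)-4-[3-(furan-3-yl)propanoyl]-4,7a-dimethyl-1-oxooctahydro-2-benzofuran-3-yl]-2-oxopropyl acetate (CNP0170401.2) | CC(=O)O[C@H](C(C)=O)[C@H]1OC(=O)[C@@]2(C)CCC[C@](C)(C(=O)CCc3ccoc3)[C@@H]12 | target

## Step count and risk

Total steps: 10. Longest linear sequence: 9 (steps 1–8 and 10); step 9 is a one-step side branch.

Steps most likely to fail:

Step 2 (ee and C2/meso ratio of the twofold asymmetric methylation are unproven on this substrate). Fallback: setting out from 3, exhaustive methylation with K2CO3 and MeI in acetone gives 5 together with its enantiomer di-tert-butyl (1R,3R)-1,3-dimethyl-2-oxocyclohexane-1,3-dicarboxylate F1 and the meso isomer di-tert-butyl (1R,3S)-1,3-dimethyl-2-oxocyclohexane-1,3-dicarboxylate F2. F2 is removed on silica and the racemate is resolved by preparative chromatography on a chiral stationary phase, so that asymmetric catalysis is replaced by resolution and the route is rejoined at 5.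

Step 3 (methylenation of a ketone lying between two quaternary carbons). Fallback: setting out from 5, MeLi with CeCl3 in THF at −78 °C adds to the activated ketone to give the tertiary alcohol di-tert-butyl (1S,3S)-2-hydroxy-1,2,3-trimethylcyclohexane-1,3-dicarboxylate F3. Dehydration with the Burgess reagent in warm toluene can only take a hydrogen from the new methyl group, so this addition–elimination sequence replaces the carbonyl olefination and rejoins the route at 6.

Step 6 (very hindered aldehyde, and unknown matched or mismatched pairing of L-proline with the chiral ring). Fallback: setting out from 9, Wittig reaction with Ph3P=CHC(O)CH3 in toluene at 100 °C gives the enone di-tert-butyl (1S,3S)-1,3-dimethyl-2-[(1E)-3-oxobut-1-en-1-yl]cyclohexane-1,3-dicarboxylate F4. Amine-catalysed asymmetric epoxidation (9-amino-9-deoxy-epi-cinchona alkaloid salt, H2O2, antipode chosen for the 2R,3S epoxide) gives the epoxy ketone di-tert-butyl (1S,3S)-2-[(2R,3S)-3-acetyloxiran-2-yl]-1,3-dimethylcyclohexane-1,3-dicarboxylate F5. TFA in CH2Cl2 then cleaves the esters and lets the cis carboxyl open the epoxide 5-exo with inversion to give the hydroxy lactone acid (3S,3aR,4S,7aS)-3-[(1S)-1-hydroxy-2-oxopropyl]-4,7a-dimethyl-1-oxooctahydro-2-benzofuran-4-carboxylic acid F6. Acetylation with Ac2O and pyridine rejoins the route at 14; here the two oxygens are set by epoxidation and anti opening instead of by the aldol.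

## Further compounds

F1 | step 2 | di-tert-butyl (1R,3R)-1,3-dimethyl-2-oxocyclohexane-1,3-dicarboxylate | CC(C)(C)OC(=O)[C@]1(C)CCC[C@@](C)(C(=O)OC(C)(C)C)C1=O
F2 | step 2 | di-tert-butyl (1R,3S)-1,3-dimethyl-2-oxocyclohexane-1,3-dicarboxylate (meso) | CC(C)(C)OC(=O)[C@@]1(C)CCC[C@@](C)(C(=O)OC(C)(C)C)C1=O
F3 | step 3 | di-tert-butyl (1S,3S)-2-hydroxy-1,2,3-trimethylcyclohexane-1,3-dicarboxylate | CC(C)(C)OC(=O)[C@@]1(C)CCC[C@](C)(C(=O)OC(C)(C)C)C1(C)O
F4 | step 6 | di-tert-butyl (1S,3S)-1,3-dimethyl-2-[(1E)-3-oxobut-1-en-1-yl]cyclohexane-1,3-dicarboxylate | CC(=O)/C=C/C1[C@@](C)(C(=O)OC(C)(C)C)CCC[C@]1(C)C(=O)OC(C)(C)C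
F5 | step 6 | di-tert-butyl (1S,3S)-2-[(2R,3S)-3-acetyloxiran-2-yl]-1,3-dimethylcyclohexane-1,3-dicarboxylate | CC(=O)[C@H]3O[C@@H]3C1[C@@](C)(C(=O)OC(C)(C)C)CCC[C@]1(C)C(=O)OC(C)(C)C
F6 | step 6 | (3S,3aR,4S,7aS)-3-[(1S)-1-hydroxy-2-oxopropyl]-4,7a-dimethyl-1-oxooctahydro-2-benzofuran-4-carboxylic acid | O[C@H](C(C)=O)[C@H]1OC(=O)[C@@]2(C)CCC[C@](C)(C(O)=O)[C@@H]12
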